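The numbering follows the carotenoid convention (C1 = methoxy-bearing quaternary carbon, ring = C2–C6, chain from C7). The five-membered ring is the only ring. Its C3–C4 edge carries no substituent, whereas the flanking atoms C2 (holding C1) and C5 (the carbinol) do. The ring is therefore assembled from a two-carbon alkyne (C3, C4) and a three-carbon enoate (C5, C6, C2). One nickel-mediated reductive (3+2) cycloaddition forms C2–C3 and C4–C5, closes the ring and sets C2. Its precursor is phenyl (E)-4-methoxy-4-methylpent-2-enoate, which already contains the intact C1 group, together with trimethylsilylacetylene. C6 alkylation, methyl addition at C5 and a C15 + C25 Wittig union finish the all-E polyene.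

Key step: step 5

Remark (assumption): the S descriptor of enone 11 and the R descriptor at C2 of the target denote the same spatial arrangement, because the CIP ranking of C3 and C6 changes on saturation; the sense of induction of the nickel–phosphine catalyst cannot be predicted, so the ligand antipode that gives (S)-11 is assumed to be chosen after a test run.

Step 1
Reactants: 1 2-methylbut-3-en-2-ol
Product: 3 3-methoxy-3-methylbut-1-ene, via sodium 2-methylbut-3-en-2-olate 2 (not isolated)
Conditions: NaH, tetraglyme, 0 °C to rt; MeI, rt; product distilled from the pot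
Reagents that add atoms: iodomethane, CI
Why: Williamson ether synthesis, in which the tertiary alkoxide attacks MeI (SN2) and the volatile ether is separated from the high-boiling solvent by distillation.

Step 2
Reactants: 3 3-methoxy-3-methylbut-1-ene
Product: 5 2-methoxy-2-methylpropanal, via secondary ozonide 4 (not isolated)
Conditions: O3, CH2Cl2, –78 °C; PPh3, –78 °C to rt; fractional distillation
Reagents that add atoms: ozone, [O-][O+]=O
Why: Ozonolysis with reductive work-up cleaves the only C=C bond, the aldehyde has no α-hydrogen, and distillation frees it from formaldehyde and Ph3P=O.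

Step 3
Reactants: 6 phenyl bromoacetate
Product: 7 (2-oxo-2-phenoxyethyl)triphenylphosphonium bromide
Conditions: PPh3, toluene, rt
Reagents that add atoms: triphenylphosphine, c1ccc(cc1)P(c1ccccc1)c1ccccc1
Why: SN2 quaternization of the phosphine by the activated α-bromo ester, with the salt expected to precipitate and the aryl ester untouched.

Step 4
Reactants: 5 2-methoxy-2-methylpropanal; 7 (2-oxo-2-phenoxyethyl)triphenylphosphonium bromide
Product: 9 phenyl (E)-4-methoxy-4-methylpent-2-enoate, via phosphorus ylide 8 (not isolated)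
Conditions: Et3N, CH2Cl2, 0 °C to rt
Reagents that add atoms: none
Why: Wittig olefination with an ester-stabilized ylide, generated by a mild amine base so that the phenyl ester survives, should give the E-enoate from the non-enolizable, electron-poor aldehyde.

Step 5
Reactants: 9 phenyl (E)-4-methoxy-4-methylpent-2-enoate; 10 ethynyltrimethylsilane
Product: 11 (4S)-4-(2-methoxypropan-2-yl)-2-(trimethylsilyl)cyclopent-2-en-1-one
Conditions: Ni(cod)2 (10 mol %), neomenthyldiphenylphosphine (20 mol %, the enantiomer that gives 11), Et3B (3 equiv), THF/MeOH, 50 °C, 10 (2 equiv) added slowly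
Reagents that add atoms: none
Why: Proposed new method: zerovalent nickel carrying the chiral phosphine binds the enoate C6=C2 bond and the alkyne, and oxidative cyclization joins C2 to the unsubstituted alkyne carbon C3 to give a nickel enolate/alkenyl–nickel metallacycle that MeOH protonates at C6. The alkenyl–nickel carbon C4 then attacks the aryl ester carbonyl C5 in a 5-exo-trig acyl substitution that expels phenoxide and closes the cyclopentenone ring, after which Et3B transfers an ethyl group to divalent nickel and β-hydride elimination with loss of ethene returns zerovalent nickel. The closest known reactions are the racemic nickel-catalysed reductive (3+2) cycloaddition of α,β-unsaturated aryl esters with alkynes and the enantioselective nickel/monophosphine reductive coupling of alkynes with aldehydes; an enantioselective enoate version has not been shown. The C2 stereocentre is set in the enantiodetermining oxidative cyclization by the chiral phosphine on nickel, which must distinguish the two enoate faces. Regioselectivity is needed and is secured by the trimethylsilyl group, which keeps its own carbon C4 on nickel so that C2–C3 forms at the terminal carbon; the phenoxide leaving group favours ring closure over simple reductive coupling, and the methyl ether is the least ionizable form of the C1 oxygen, the hindered β-carbon C2 remaining the reactivity risk.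

Step 6
Reactants: 11 (4S)-4-(2-methoxypropan-2-yl)-2-(trimethylsilyl)cyclopent-2-en-1-one
Product: 13 (4S,5R)-5-[(benzyloxy)methyl]-4-(2-methoxypropan-2-yl)-2-(trimethylsilyl)cyclopent-2-en-1-one, via lithium dienolate 12 (not isolated)
Conditions: LiN(iPr)2, THF, –78 °C; BnOCH2Cl, –78 to –40 °C
Reagents that add atoms: benzyl chloromethyl ether, ClCOCc1ccccc1
Why: Kinetic enolate alkylation, in which only C6 carries an α-hydrogen (C4 is vinylic) and the cross-conjugated lithium enolate is alkylated by the reactive chloromethyl ether on the face opposite the bulky C2 substituent, so C7 is set trans to C1 by substrate control.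

Step 7
Reactants: 13 (4S,5R)-5-[(benzyloxy)methyl]-4-(2-methoxypropan-2-yl)-2-(trimethylsilyl)cyclopent-2-en-1-one
Product: 15 (2R,3R)-2-[(benzyloxy)methyl]-3-(2-methoxypropan-2-yl)cyclopentan-1-one, via alpha-silyl ketone 14 (not isolated)
Conditions: H2 (1 atm), Pd/C, pyridine, EtOAc, rt; then Bu4NF, AcOH, THF, 0 °C
Reagents that add atoms: none
Why: Heterogeneous hydrogenation saturates C3=C4 while pyridine suppresses benzyl ether hydrogenolysis, and fluoride then cleaves the activated C–Si bond of the α-silyl ketone (protodesilylation through the C4 enolate, buffered by AcOH so that C6 keeps its favoured trans configuration and benzyl alcohol is not eliminated).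

Step 8
Reactants: 15 (2R,3R)-2-[(benzyloxy)methyl]-3-(2-methoxypropan-2-yl)cyclopentan-1-one
Product: 16 (1R,2R,3R)-2-[(benzyloxy)methyl]-3-(2-methoxypropan-2-yl)-1-methylcyclopentan-1-ol
Conditions: MeLi, CeCl3, THF, –78 °C
Reagents that add atoms: methyllithium, [Li]C
Why: Organocerium 1,2-addition, in which the weakly basic reagent adds to the enolizable β-alkoxy ketone without elimination, and attack on the C5 face opposite the adjacent C6 benzyloxymethyl group should place the methyl cis to the C2 substituent and the hydroxyl cis to C7, as the target requires.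

Step 9
Reactants: 16 (1R,2R,3R)-2-[(benzyloxy)methyl]-3-(2-methoxypropan-2-yl)-1-methylcyclopentan-1-ol
Product: 17 (1R,2R,3R)-2-(hydroxymethyl)-3-(2-methoxypropan-2-yl)-1-methylcyclopentan-1-ol
Conditions: H2, Pd(OH)2/C, EtOH, rt
Reagents that add atoms: none
Why: Hydrogenolysis of the benzyl ether over palladium leaves the tertiary alcohol, the methyl ether and all three stereocentres untouched.

Step 10
Reactants: 17 (1R,2R,3R)-2-(hydroxymethyl)-3-(2-methoxypropan-2-yl)-1-methylcyclopentan-1-ol
Product: 19 (3E)-4-[(1S,2R,5R)-2-hydroxy-5-(2-methoxypropan-2-yl)-2-methylcyclopentyl]but-3-en-2-one, via hydroxy aldehyde 18 (not isolated)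
Conditions: TEMPO (cat.), PhI(OAc)2, CH2Cl2, rt; then Ph3P=CHC(O)CH3 (2.5 equiv), 40 °C
Reagents that add atoms: 1-(triphenyl-λ5-phosphanylidene)propan-2-one, CC(=O)C=P(c1ccccc1)(c1ccccc1)c1ccccc1
Why: Oxoammonium oxidation is selective for the primary alcohol, and trapping the epimerizable β-hydroxy aldehyde in the same flask by Wittig olefination with the stabilized acetonyl ylide should give the E-enone (C7=C8) without exposure to base.

Step 11
Reactants: 19 (3E)-4-[(1S,2R,5R)-2-hydroxy-5-(2-methoxypropan-2-yl)-2-methylcyclopentyl]but-3-en-2-one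
Product: 20 (1E)-1-[(1S,2R,5R)-2-hydroxy-5-(2-methoxypropan-2-yl)-2-methylcyclopentyl]-3-methylpenta-1,4-dien-3-ol (both C9 epimers)
Conditions: CH2=CHMgBr (3 equiv), THF, –20 to 0 °C
Reagents that add atoms: vinylmagnesium bromide, C=C[Mg]Br
Why: Grignard 1,2-addition to the conjugated methyl ketone (the first equivalent is consumed by the hydroxyl) gives the divinyl carbinol, whose C9 configuration is irrelevant because the centre is destroyed in step 12.

Step 12
Reactants: 20 (1E)-1-[(1S,2R,5R)-2-hydroxy-5-(2-methoxypropan-2-yl)-2-methylcyclopentyl]-3-methylpenta-1,4-dien-3-ol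
Product: 21 {(2E,4E)-5-[(1S,2R,5R)-2-hydroxy-5-(2-methoxypropan-2-yl)-2-methylcyclopentyl]-3-methylpenta-2,4-dien-1-yl}triphenylphosphonium bromide
Conditions: PPh3·HBr, MeOH, 0 °C to rt
Reagents that add atoms: triphenylphosphine hydrobromide, Br.c1ccc(cc1)P(c1ccccc1)c1ccccc1
Why: Acid-promoted ionization of the doubly allylic tertiary alcohol and capture of the pentadienyl cation by PPh3 at the unhindered terminus C11 (allylic transposition, the standard entry to C15 Wittig salts) should give the dienyl salt, while the non-allylic C5 hydroxyl and the C1 methyl ether do not ionize.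

Step 13
Reactants: 22 pseudoionone, (3E,5E)-6,10-dimethylundeca-3,5,9-trien-2-one
Product: 23 (4E,6E)-3,7,11-trimethyldodeca-1,4,6,10-tetraen-3-ol (racemic)
Conditions: CH2=CHMgBr, THF, 0 °C
Reagents that add atoms: vinylmagnesium bromide, C=C[Mg]Br
Why: Grignard 1,2-addition to the dienone gives the tertiary vinyl carbinol.

Step 14
Reactants: 23 (4E,6E)-3,7,11-trimethyldodeca-1,4,6,10-tetraen-3-ol
Product: 24 [(2E,4E,6E)-3,7,11-trimethyldodeca-2,4,6,10-tetraen-1-yl]triphenylphosphonium bromide
Conditions: PPh3·HBr, MeOH, 0 °C to rt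
Reagents that add atoms: triphenylphosphine hydrobromide, Br.c1ccc(cc1)P(c1ccccc1)c1ccccc1
Why: The same allylic transposition via the extended allyl cation, with phosphine attack at the terminal CH2, gives the conjugated trienyl phosphonium salt.

Step 15
Reactants: 24 [(2E,4E,6E)-3,7,11-trimethyldodeca-2,4,6,10-tetraen-1-yl]triphenylphosphonium bromide; 25 (2E,4E,6E)-2,7-dimethylocta-2,4,6-trienedial
Product: 27 (2E,4E,6E,8E,10E,12E,14E)-2,7,11,15,19-pentamethylicosa-2,4,6,8,10,12,14,18-octaenal, via psi-end ylide 26 (not isolated)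
Conditions: NaOMe, MeOH/CH2Cl2, 0 °C to rt, 25 (3 equiv), salt added slowly; then heptane, reflux (Z to E)
Reagents that add atoms: none
Why: Wittig olefination of one formyl group of the symmetrical dialdehyde, kept in excess to suppress double condensation, forms C11'=C12', and the new disubstituted bond should equilibrate to E on heating.

Step 16
Reactants: 21 {(2E,4E)-5-[(1S,2R,5R)-2-hydroxy-5-(2-methoxypropan-2-yl)-2-methylcyclopentyl]-3-methylpenta-2,4-dien-1-yl}triphenylphosphonium bromide; 27 (2E,4E,6E,8E,10E,12E,14E)-2,7,11,15,19-pentamethylicosa-2,4,6,8,10,12,14,18-octaenal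
Product: 29 (1R,2S,3R)-3-(2-methoxypropan-2-yl)-1-methyl-2-[(1E,3E,5E,7E,9E,11E,13E,15E,17E,19E)-3,7,12,16,20,24-hexamethylpentacosa-1,3,5,7,9,11,13,15,17,19,23-undecaen-1-yl]cyclopentan-1-ol, via cyclo-end ylide 28 (not isolated)
Conditions: NaOMe, MeOH/CH2Cl2, 0 °C to rt; then EtOH, reflux, argon, dark (Z to E); crystallization
Reagents that add atoms: none
Why: Wittig olefination joins C11 to C12 in the presence of the free tertiary hydroxyl, and the sterically strained 11Z isomer should isomerize thermally to the all-E polyene without touching the three ring stereocentres.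

Compound list
1 | 2-methylbut-3-en-2-ol | CC(C)(O)C=C | starting material
2 | sodium 2-methylbut-3-en-2-olate | [Na+].[O-]C(C)(C)C=C | intermediate
3 | 3-methoxy-3-methylbut-1-ene | COC(C)(C)C=C | intermediate
4 | 3-(2-methoxypropan-2-yl)-1,2,4-trioxolane (secondary ozonide, racemic) | COC(C)(C)C1OCOO1 | intermediate
5 | 2-methoxy-2-methylpropanal | COC(C)(C)C=O | intermediate
6 | phenyl bromoacetate | BrCC(=O)Oc1ccccc1 | starting material
7 | (2-oxo-2-phenoxyethyl)triphenylphosphonium bromide | [Br-].O=C(C[P+](c1ccccc1)(c1ccccc1)c1ccccc1)Oc1ccccc1 | intermediate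
8 | phenyl (triphenyl-λ5-phosphanylidene)acetate | O=C(C=P(c1ccccc1)(c1ccccc1)c1ccccc1)Oc1ccccc1 | intermediate
9 | phenyl (E)-4-methoxy-4-methylpent-2-enoate | COC(C)(C)/C=C/C(=O)Oc1ccccc1 | intermediate
10 | ethynyltrimethylsilane | C#C[Si](C)(C)C | starting material
11 | (4S)-4-(2-methoxypropan-2-yl)-2-(trimethylsilyl)cyclopent-2-en-1-one | COC(C)(C)[C@@H]1C=C([Si](C)(C)C)C(=O)C1 | intermediate
12 | lithium (3S)-3-(2-methoxypropan-2-yl)-5-(trimethylsilyl)cyclopenta-1,4-dien-1-olate | [Li+].COC(C)(C)[C@@H]1C=C([Si](C)(C)C)C([O-])=C1 | intermediate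
13 | (4S,5R)-5-[(benzyloxy)methyl]-4-(2-methoxypropan-2-yl)-2-(trimethylsilyl)cyclopent-2-en-1-one | COC(C)(C)[C@@H]1C=C([Si](C)(C)C)C(=O)[C@H]1COCc1ccccc1 | intermediate
14 | (2R,3R)-2-[(benzyloxy)methyl]-3-(2-methoxypropan-2-yl)-5-(trimethylsilyl)cyclopentan-1-one (C5 epimers) | COC(C)(C)[C@@H]1CC([Si](C)(C)C)C(=O)[C@H]1COCc1ccccc1 | intermediate
15 | (2R,3R)-2-[(benzyloxy)methyl]-3-(2-methoxypropan-2-yl)cyclopentan-1-one | COC(C)(C)[C@@H]1CCC(=O)[C@H]1COCc1ccccc1 | intermediate
16 | (1R,2R,3R)-2-[(benzyloxy)methyl]-3-(2-methoxypropan-2-yl)-1-methylcyclopentan-1-ol | COC(C)(C)[C@@H]1CC[C@@](C)(O)[C@H]1COCc1ccccc1 | intermediate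
17 | (1R,2R,3R)-2-(hydroxymethyl)-3-(2-methoxypropan-2-yl)-1-methylcyclopentan-1-ol | COC(C)(C)[C@@H]1CC[C@@](C)(O)[C@H]1CO | intermediate
18 | (1S,2R,5R)-2-hydroxy-5-(2-methoxypropan-2-yl)-2-methylcyclopentane-1-carbaldehyde | COC(C)(C)[C@@H]1CC[C@@](C)(O)[C@H]1C=O | intermediate
19 | (3E)-4-[(1S,2R,5R)-2-hydroxy-5-(2-methoxypropan-2-yl)-2-methylcyclopentyl]but-3-en-2-one | COC(C)(C)[C@@H]1CC[C@@](C)(O)[C@H]1/C=C/C(C)=O | intermediate
20 | (1E)-1-[(1S,2R,5R)-2-hydroxy-5-(2-methoxypropan-2-yl)-2-methylcyclopentyl]-3-methylpenta-1,4-dien-3-ol (C3 epimers of the chain) | COC(C)(C)[C@@H]1CC[C@@](C)(O)[C@H]1/C=C/C(C)(O)C=C | intermediate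
21 | {(2E,4E)-5-[(1S,2R,5R)-2-hydroxy-5-(2-methoxypropan-2-yl)-2-methylcyclopentyl]-3-methylpenta-2,4-dien-1-yl}triphenylphosphonium bromide | [Br-].COC(C)(C)[C@@H]1CC[C@@](C)(O)[C@H]1/C=C/C(C)=C/C[P+](c1ccccc1)(c1ccccc1)c1ccccc1 | intermediate
22 | pseudoionone, (3E,5E)-6,10-dimethylundeca-3,5,9-trien-2-one | CC(=O)/C=C/C=C(C)/CCC=C(C)C | starting material
23 | (4E,6E)-3,7,11-trimethyldodeca-1,4,6,10-tetraen-3-ol (racemic) | C=CC(C)(O)/C=C/C=C(C)/CCC=C(C)C | intermediate
24 | [(2E,4E,6E)-3,7,11-trimethyldodeca-2,4,6,10-tetraen-1-yl]triphenylphosphonium bromide | [Br-].c1ccccc1[P+](c1ccccc1)(c1ccccc1)C/C=C(C)/C=C/C=C(C)/CCC=C(C)C | intermediate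
25 | (2E,4E,6E)-2,7-dimethylocta-2,4,6-trienedial (C10 dialdehyde) | O=C/C(C)=C/C=C/C=C(C)/C=O | starting material
26 | triphenyl[(2E,4E,6E)-3,7,11-trimethyldodeca-2,4,6,10-tetraen-1-ylidene]-λ5-phosphane | c1ccccc1P(c1ccccc1)(c1ccccc1)=C/C=C(C)/C=C/C=C(C)/CCC=C(C)C | intermediate
27 | (2E,4E,6E,8E,10E,12E,14E)-2,7,11,15,19-pentamethylicosa-2,4,6,8,10,12,14,18-octaenal (C25 aldehyde) | O=C/C(C)=C/C=C/C=C(C)/C=C/C=C(C)/C=C/C=C(C)/CCC=C(C)C | intermediate
28 | {(2E,4E)-5-[(1S,2R,5R)-2-hydroxy-5-(2-methoxypropan-2-yl)-2-methylcyclopentyl]-3-methylpenta-2,4-dien-1-ylidene}triphenyl-λ5-phosphane | COC(C)(C)[C@@H]1CC[C@@](C)(O)[C@H]1/C=C/C(C)=C/C=P(c1ccccc1)(c1ccccc1)c1ccccc1 | intermediate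
29 | CNP0380368.2, (2R,5R,6S)-1-methoxy-2,6-cyclolycopen-5-ol; (1R,2S,3R)-3-(2-methoxypropan-2-yl)-1-methyl-2-[(1E,3E,5E,7E,9E,11E,13E,15E,17E,19E)-3,7,12,16,20,24-hexamethylpentacosa-1,3,5,7,9,11,13,15,17,19,23-undecaen-1-yl]cyclopentan-1-ol | COC(C)(C)[C@@H]1CC[C@@](C)(O)[C@H]1/C=C/C(C)=C/C=C/C(C)=C/C=C/C=C(C)/C=C/C=C(C)/C=C/C=C(\C)CCC=C(C)C | target

Total step count: 16. Longest linear sequence: 12 steps (steps 1, 2, 4 to 12 and 16, from 2-methylbut-3-en-2-ol).

Steps most likely to fail

Step 5. The oxidative cyclization may stall at the neopentyl-type β-carbon C2, nickel may ionize the allylic C1–OMe bond, or the chiral phosphine may give poor facial discrimination of the enoate. The fallback uses known chemistry only, sets out from aldehyde 5 and comes back at ketone 15. A Stetter reaction of 5 with methyl vinyl ketone (thiazolium chloride catalyst, Et3N, EtOH, 80 °C) should give 6-methoxy-6-methylheptane-2,5-dione F1. Intramolecular aldol condensation (NaOH, aqueous EtOH, reflux) should then close the ring at C2–C6 and give 3-(2-methoxypropan-2-yl)cyclopent-2-en-1-one F2. Copper hydride asymmetric conjugate reduction (CuCl, NaOtBu, p-Tol-BINAP of the required handedness, Ph2SiH2, toluene) would set C2 by hydride delivery and give the regiodefined enol silane {[(3R)-3-(2-methoxypropan-2-yl)cyclopent-1-en-1-yl]oxy}diphenylsilane F3. Alkylation of F3 in the same flask with BnOCH2Cl and tetrabutylammonium difluorotriphenylsilicate, trans to the C2 substituent, should give 15, from which step 8 continues.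

Step 8. The organocerium reagent may be steered by the bulky C2 substituent instead of the C6 side chain, giving poor or inverted facial selectivity at C5, and enolization with β-elimination of benzyl alcohol may compete. The fallback sets out from ketone 15 and comes back at alcohol 16. It uses the fact that the same facial bias then delivers oxygen instead of carbon. Non-basic methylenation (Zn, CH2Br2, TiCl4, THF) should give ({[(1S,5R)-5-(2-methoxypropan-2-yl)-2-methylidenecyclopentyl]methoxy}methyl)benzene F4. Epoxidation with mCPBA (NaHCO3, CH2Cl2) on the face that the methyl nucleophile preferred should give (3R,4R,5R)-4-[(benzyloxy)methyl]-5-(2-methoxypropan-2-yl)-1-oxaspiro[2.4]heptane F5, with the oxygen cis to C7. LiEt3BH (THF, 0 °C) should open the epoxide at its CH2 terminus to 16.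

Step 12. Under the acidic conditions the pentadienyl cation may be trapped by the C5 hydroxyl after C7=C8 isomerization (cyclic ether formation) or may lose a proton to give elimination products. The fallback reverses the polarity of the last union so that no cation is generated on the cyclopentane half; it sets out from enone 19 and C25 aldehyde 27 and comes back at target 29. Horner–Wadsworth–Emmons reaction of 19 with diethyl cyanomethylphosphonate (NaH, THF) should give (2E,4E)-5-[(1S,2R,5R)-2-hydroxy-5-(2-methoxypropan-2-yl)-2-methylcyclopentyl]-3-methylpenta-2,4-dienenitrile F6, from which the 9Z isomer is separated. Reduction with iBu2AlH (toluene, –78 °C, aqueous work-up) should give (2E,4E)-5-[(1S,2R,5R)-2-hydroxy-5-(2-methoxypropan-2-yl)-2-methylcyclopentyl]-3-methylpenta-2,4-dienal F7. In parallel, 27 is reduced with NaBH4 (MeOH, 0 °C) to (2E,4E,6E,8E,10E,12E,14E)-2,7,11,15,19-pentamethylicosa-2,4,6,8,10,12,14,18-octaen-1-ol F8. PPh3·HBr (MeOH) converts F8 into [(2E,4E,6E,8E,10E,12E,14E)-2,7,11,15,19-pentamethylicosa-2,4,6,8,10,12,14,18-octaen-1-yl]triphenylphosphonium bromide F9. NaOMe turns F9 into [(2E,4E,6E,8E,10E,12E,14E)-2,7,11,15,19-pentamethylicosa-2,4,6,8,10,12,14,18-octaen-1-ylidene]triphenyl-λ5-phosphane F10, which condenses with F7 at C11=C12 to give 29 after thermal Z to E isomerization.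

Further compounds
F1 | step 5 | 6-methoxy-6-methylheptane-2,5-dione | COC(C)(C)C(=O)CCC(C)=O
F2 | step 5 | 3-(2-methoxypropan-2-yl)cyclopent-2-en-1-one | COC(C)(C)C1=CC(=O)CC1
F3 | step 5 | {[(3R)-3-(2-methoxypropan-2-yl)cyclopent-1-en-1-yl]oxy}diphenylsilane | COC(C)(C)[C@@H]1CCC(O[SiH](c2ccccc2)c2ccccc2)=C1
F4 | step 8 | ({[(1S,5R)-5-(2-methoxypropan-2-yl)-2-methylidenecyclopentyl]methoxy}methyl)benzene | COC(C)(C)[C@@H]1CCC(=C)[C@H]1COCc1ccccc1
F5 | step 8 | (3R,4R,5R)-4-[(benzyloxy)methyl]-5-(2-methoxypropan-2-yl)-1-oxaspiro[2.4]heptane | COC(C)(C)[C@@H]1CC[C@@]2(OC2)[C@H]1COCc1ccccc1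
F6 | step 12 | (2E,4E)-5-[(1S,2R,5R)-2-hydroxy-5-(2-methoxypropan-2-yl)-2-methylcyclopentyl]-3-methylpenta-2,4-dienenitrile | COC(C)(C)[C@@H]1CC[C@@](C)(O)[C@H]1/C=C/C(C)=C/C#N
F7 | step 12 | (2E,4E)-5-[(1S,2R,5R)-2-hydroxy-5-(2-methoxypropan-2-yl)-2-methylcyclopentyl]-3-methylpenta-2,4-dienal | COC(C)(C)[C@@H]1CC[C@@](C)(O)[C@H]1/C=C/C(C)=C/C=O
F8 | step 12 | (2E,4E,6E,8E,10E,12E,14E)-2,7,11,15,19-pentamethylicosa-2,4,6,8,10,12,14,18-octaen-1-ol | OC/C(C)=C/C=C/C=C(C)/C=C/C=C(C)/C=C/C=C(C)/CCC=C(C)C
F9 | step 12 | [(2E,4E,6E,8E,10E,12E,14E)-2,7,11,15,19-pentamethylicosa-2,4,6,8,10,12,14,18-octaen-1-yl]triphenylphosphonium bromide | [Br-].c1ccccc1[P+](c1ccccc1)(c1ccccc1)C/C(C)=C/C=C/C=C(C)/C=C/C=C(C)/C=C/C=C(C)/CCC=C(C)C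
F10 | step 12 | [(2E,4E,6E,8E,10E,12E,14E)-2,7,11,15,19-pentamethylicosa-2,4,6,8,10,12,14,18-octaen-1-ylidene]triphenyl-λ5-phosphane | c1ccccc1P(c1ccccc1)(c1ccccc1)=C/C(C)=C/C=C/C=C(C)/C=C/C=C(C)/C=C/C=C(C)/CCC=C(C)C
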